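Late in the east and south runs free monomer falls ever more slowly, a levelling-off the trade calls dead-end polymerisation, so I fold each run into one pure number, its reach: the natural logarithm of charged over free monomer where the fall levels off.

all flasks: free monomer 0.061 M; radical scavenger 0.03 mol%

| flask | initiator | remark | time |
|---|---|---|---|
| east | 0.25 mol% | run made earlier |  |
| south | 1 mol% | run made earlier |  |
| flask | 0.5 mol% |  | 4.0 d |

| run | time / d | monomer in chains / % | free monomer / % |
|---|---|---|---|
| east | 0.208 | 13.8 | 85.7 |
| east | 0.333 | 21.9 | 78.0 |
| east | 0.500 | 29.0 | 69.9 |
| east | 0.833 | 39.8 | 59.7 |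
| east | 1.67 | 52.5 | 46.2 |
| east | 2.50 | 58.7 | 40.9 |
| south | 0.417 | 46.1 | 53.5 |
| south | 0.833 | 64.9 | 33.4 |
| south | 1.25 | 75.5 | 25.0 |
| south | 1.67 | 78.9 | 20.3 |
| south | 2.08 | 83.1 | 17.1 |
| south | 2.50 | 83.7 | 15.6 |

(scatter of a reading: 0.5 percentage points)

- what may be going on: 2 growing radical -> dead chain; free monomer + growing radical -> monomer in chains + growing radical; free monomer + initiating radical -> growing radical + monomer in chains; growing radical + radical scavenger -> ended chains; initiator -> 2 initiating radical

1. concentration of monomer in chains at 4.0 d, in M
2. concentration of free monomer at 4.0 d, in M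

Between the readings at 0.833 d, 1.67 d and 2.50 d that logarithm gains 0.256, then 0.122 in east, and 0.498, then 0.263 in south, so each step brings about half of the one before. Summing the shrinking steps gives reaches, read with the scatter, of 1.00 for east and 2.15 for south. Their ratio, 2.15, stands near 2.00, the square root of the ratio of initiator loadings, so, with free monomer and radical scavenger charged alike, I let reach follow that root. The flask's loading then gives it the geometric mean, a reach of 1.47.

Reach used in full leaves the flask 23.0% free monomer. Is one number enough? I carry the shrinking of the steps in east and south over to the flask, and by 4.0 d I reckon they leave 3.63% of the reach unused, which lifts my figure for the flask to 24.2%, or 0.0148 M. The last east readings add to 99.6%, near the whole charge for a scatter of 0.5 percentage points on each, so I take the two forms as adding to the charge and put [monomer in chains] in the flask at 0.0462 M.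

The forecast says “The scavenger causes only a slight early lag” and gives 0.046 M and 0.0148 M; the flask gives 0.0459 M and 0.0151 M.

    2 growing radical → dead chain (k = 7.30 × 10⁷ L mol⁻¹ s⁻¹)
    free monomer + growing radical → monomer in chains + growing radical, rate k2*[growing radical]*[free monomer] (k = 5.80 × 10⁶ L mol⁻¹ h⁻¹)
    free monomer + initiating radical → growing radical + monomer in chains (k = 25000 L mol⁻¹ s⁻¹)
    growing radical + radical scavenger → ended chains (k = 1.00 × 10⁸ L mol⁻¹ s⁻¹)
    initiator → 2 initiating radical (k = 0.0750 h⁻¹)

At 0.459 d in the flask the initiator's half-life is 0.39 d, shorter than the 0.81 d of free monomer by chain growth. At 4.00 d the flask holds 0.0747% of its charged initiator and 24.7% of its charged free monomer. In the neighbour flask with 0.12 mol% initiator, the root rule gives a reach of 0.721 and, with the same unused part, 49.9% free monomer. The computed neighbour holds 52.5%, or 0.0320 M.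

The runs were generated by integration with constants of no real substance, and the scatter is random.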